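Write the balance of the starting material, the smaller charge: what leaves it appears as mono adduct, since the highest bis adduct read is 1.8% against a scatter of 1 percentage point.

the same everywhere: starting material 0.090 M
- oak: partner 2.7 equiv; run made earlier
- cedar: partner 4.5 equiv; run made earlier
- zeta: partner 2.00 equiv; time 40 h
- eta: partner 3.00 equiv; time 40 h

- oak (time / h: bis adduct / %, mono adduct / %, starting material / %): 1.50: 0, 15.0, 84.8; 2.50: 0, 21.2, 77.1; 4.00: 0.4, 26.9, 73.0; 8.00: 0.1, 35.0, 63.7; 12.0: 1.5, 40.1, 59.5; 20.0: 0, 46.0, 50.9
- cedar (time / h: bis adduct / %, mono adduct / %, starting material / %): 1.33: 0.4, 23.0, 76.4; 4.00: 0.6, 39.8, 57.5; 8.00: 0.8, 50.9, 47.8; 10.0: 0, 54.6, 43.5; 15.0: 1.0, 61.5, 38.9; 20.0: 1.8, 63.9, 33.8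

(each reading ± 1 percentage point)

- which of these holds the largest part of the starting material at the end of zeta (mono adduct / triple product / bis adduct / starting material)
- which of these holds the largest part of the starting material at the end of eta (mono adduct / triple product / bis adduct / starting material)
- final bis adduct in zeta, as a percentage of the starting material charged

- amounts and yields of mono adduct count crystals too
- given per volume of solution although it is solid: crystals
- the numbers in the tables scatter by 1 percentage point (one standard deviation)
- reactions considered so far: starting material + partner -> mono adduct; partner + mono adduct -> bis adduct; partner + bis adduct -> triple product; partner <-> dormant form; partner -> decomposed reagent; crystals <-> mono adduct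

1. The first time is the starting material's pseudo-first-order time at full partner, read from the first point: 9.10 h in oak, and 4.94 h in cedar, shorter with more partner.
2. The second is the partner's working life: the hours at full strength that equal the loss seen by 20.0 h. The exponent −ln(fraction left) is this life over the first time. We read 6.14 h in oak and 5.36 h in cedar, both shorter than the run, so the partner fades early.
3. The two working lives differ by 0.780 h, so we let the exponent scale with equivalents: 0.246 /equiv at 20.0 h. Cedar's exponent grew 1.30-fold from 10.0 h to 20.0 h. We assume the same for the next doubling, which gives 0.320 /equiv, the reach per equivalent at 40 h.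
4. In this balance mono adduct leads once the exponent passes 0.693. We reckon 0.640 for zeta, below it, leaving 52.7% starting material, and 0.960 for eta, above it, leaving 38.3%.
5. The forecast says starting material for zeta, mono adduct for eta and 0.5% bis adduct: “This is close, but SM is slightly ahead”.
6. Zeta ends with 53.6% starting material, more than its 45.5% mono adduct, and with 0.557% bis adduct. Eta ends with 60.1% mono adduct, more than its 38.4% starting material.

    starting material + partner → mono adduct (k = 0.0100 /M/min)
    partner + mono adduct → bis adduct (k = 0.0110 /M/min)
    partner + bis adduct → triple product (k = 0.0150 /M/min)
    partner ⇌ dormant form (K = 2.50, k = 0.00360 /min)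
    partner → decomposed reagent (k = 0.00150 /min)
    crystals ⇌ mono adduct, rate k6*(cs6 - [mono adduct]) while solid is left; crystals form when [mono adduct] > cs6 (solubility = 0.910 mM, k = 0.140 /min)

7. Take zeta with 1.20 equiv of partner, read at 40.0 h. The reach gives an exponent of 0.384, so 68.1% starting material. That neighbour holds 69.3% starting material, 30.2% mono adduct and 0.363% bis adduct.

The numbers in the tables are simulated with made-up constants; the scatter is artificial.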